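**Retrosynthetic overview**
1. 24 ⇐ global desilylation and Felkin–Anh reduction of the trans-3-aroyloxolane 22. The reduction sets the (S)-carbinol next to C3.
2. 22 ⇐ aryllithium 17 + α-methylene-γ-butyrolactone 16 in one flask: 1,2-addition, lactol opening, then 5-endo-trig oxa-Michael closure of the O1–C2 bond. The ring oxygen moves from the acyl carbon to the exocyclic methylene carbon.
3. Enabling feature: in the oxolane, C2 (the CH2 on O1) lies β to the benzylic carbinol carbon on C3, so at the ketone level O1–C2 is the C–O bond of a β-alkoxy aryl ketone. O1, C5, C4, C3, C2 and that benzylic carbon are exactly the atoms of a 4-substituted 3-methylideneoxolan-2-one.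
4. 16 ⇐ Eschenmoser methylenation of lactone 13 ⇐ Evans-type Mg-catalysed anti-aldol of succinyl imide 8 with aldehyde 2, which sets C4 and the (R)-carbinol.
5. Ring order: γ-lactone first (step 7), then its transposition into the oxolane (step 9). Both arenes are bought.

Key step: step 9

Remark: Ar = 3-methoxy-4-(triisopropylsilyloxy)phenyl and TIPS = triisopropylsilyl. The Mg-catalysed anti-aldol is assumed to follow the usual sense for N-acyloxazolidinones (chelated Z-enolate, attack anti to the benzyl group), which calls for the (R)-auxiliary.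

Step 1
Reactants: 1 vanillin
Product: 2 3-methoxy-4-(triisopropylsilyloxy)benzaldehyde
Conditions: TIPSCl, imidazole, DMF, rt
Reagents that add atoms: chlorotriisopropylsilane (TIPSCl), CC(C)[Si](Cl)(C(C)C)C(C)C
Why: Imidazole-promoted O-silylation of a phenol; TIPS is chosen because it should survive LDA, aryllithium and lithium alkoxides and leave with fluoride at the end.

Step 2
Reactants: 3 4-bromo-2-methoxyphenol
Product: 4 (4-bromo-2-methoxyphenoxy)triisopropylsilane
Conditions: TIPSCl, imidazole, DMF, rt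
Reagents that add atoms: chlorotriisopropylsilane (TIPSCl), CC(C)[Si](Cl)(C(C)C)C(C)C
Why: Same O-silylation of a phenol; the para-bromide is kept for the later bromine–lithium exchange.

Step 3
Reactants: 5 (R)-4-benzyl-1,3-oxazolidin-2-one, 6 4-tert-butoxy-4-oxobutanoic acid
Product: 8 tert-butyl 4-[(4R)-4-benzyl-2-oxo-1,3-oxazolidin-3-yl]-4-oxobutanoate, via mixed pivalic anhydride 7 (not isolated)
Conditions: 6, PivCl, Et3N, THF, −20 °C; then LiCl, 5, −20 °C → rt
Reagents that add atoms: none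
Why: N-Acylation of an Evans oxazolidinone through the mixed pivalic anhydride (LiCl/Et3N variant), which needs no strong base and leaves the tert-butyl ester alone; no stereocentre is formed.

Step 4
Reactants: 8 succinyl imide, 2 aldehyde
Product: 10 tert-butyl (3S,4R)-3-{[(4R)-4-benzyl-2-oxo-1,3-oxazolidin-3-yl]carbonyl}-4-hydroxy-4-Ar-butanoate, via TMS ether 9 (not isolated)
Conditions: MgCl2 (20 mol %), Et3N, TMSCl, EtOAc, rt; then PPTS (cat.), MeOH, 0 °C
Reagents that add atoms: none
Why: Evans-type magnesium halide-catalysed anti-aldol reaction: soft enolisation gives the Mg-chelated Z-enolate, the non-enolisable aromatic aldehyde attacks the face anti to the (R)-benzyl group and TMSCl traps the aldolate irreversibly, which should set the anti pair (3S,4R), while the tert-butyl ester keeps the freed carbinol from lactonising.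

Step 5
Reactants: 10 anti-aldol adduct
Product: 11 tert-butyl (3S,4R)-3-{[(4R)-4-benzyl-2-oxo-1,3-oxazolidin-3-yl]carbonyl}-4-Ar-4-(triisopropylsilyloxy)butanoate
Conditions: TIPSOTf, 2,6-lutidine, CH2Cl2, −20 → 0 °C
Reagents that add atoms: triisopropylsilyl triflate (TIPSOTf), CC(C)[Si](OS(=O)(=O)C(F)(F)F)(C(C)C)C(C)C
Why: Silyl triflate/2,6-lutidine silylation, too weakly basic for retro-aldol and harmless to the tert-butyl ester at or below 0 °C; the bulky TIPS group is chosen because it should not migrate to a neighbouring alkoxide in steps 7 and 9.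

Step 6
Reactants: 11 silylated imide
Product: 12 tert-butyl (3R,4R)-3-(hydroxymethyl)-4-Ar-4-(triisopropylsilyloxy)butanoate
Conditions: LiBH4, MeOH (1 equiv), THF, 0 °C
Reagents that add atoms: none
Why: Reductive removal of the Evans auxiliary with LiBH4, which attacks the activated exocyclic imide carbonyl much faster than a tert-butyl ester; both stereocentres are untouched and 5 is recovered.

Step 7
Reactants: 12 hydroxy ester
Product: 13 (4R)-4-[(R)-Ar(triisopropylsilyloxy)methyl]oxolan-2-one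
Conditions: KOt-Bu (10 mol %), THF, 0 °C
Reagents that add atoms: none
Why: Alkoxide-catalysed intramolecular transesterification (5-exo-trig lactonisation), chain-carried by the expelled tert-butoxide; no acid is used, so the electron-rich benzylic silyl ether is safe.

Step 8
Reactants: 13 lactone
Product: 16 (4R)-3-methylidene-4-[(R)-Ar(triisopropylsilyloxy)methyl]oxolan-2-one, via Mannich base 14 (not isolated), via methiodide 15 (not isolated)
Conditions: LDA, THF, −78 °C; Me2N=CH2+ I−, −78 °C → rt; MeI, THF, rt; aq NaHCO3, CH2Cl2, rt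
Reagents that add atoms: Eschenmoser's salt, C=[N+](C)C.[I-]
Why: Lactone α-methylenation by the Eschenmoser-salt Mannich reaction, N-methylation and E1cB (Hofmann-type) elimination; the centre made at C3 in 14 is erased again and the weak base avoids isomerisation to the endocyclic butenolide.

Step 9
Reactants: 16 α-methylene lactone, 4 aryl bromide
Product: 22 [(3R,4R)-4-{(R)-Ar(triisopropylsilyloxy)methyl}oxolan-3-yl](Ar)methanone, via aryllithium 17 (not isolated), via lithium lactolate 18 (not isolated), via keto alkoxide 19 (not isolated), via lithium enolate 20 (not isolated), via cis ketone 21 (not isolated)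
Conditions: 4, n-BuLi (1.0 equiv), THF, −78 °C; add to 16, THF (dilute), −78 °C, 1 h; t-BuOH, −78 °C → rt; AcOH
Reagents that add atoms: none
Why: Proposed new method: the hard aryllithium 17 adds 1,2 to the lactone carbonyl of 16, lactolate 18 opens on warming to the 2-aroylallyl alkoxide 19, and its primary alkoxide attacks the terminal methylene carbon in an oxa-Michael addition that forms the O1–C2 bond, so the ring oxygen moves from the acyl carbon to the methylene carbon. The closest known reaction types are the single addition of aryllithiums to γ-butyrolactones (giving γ-hydroxy ketones) and the alkoxide 5-endo-trig cyclisation of homoallylic alcohols onto 1,1-disubstituted vinyl sulfones; their combination on an α-methylene lactone is new. The only ring closed is the oxolane, in the 5-endo-trig mode, which is kinetically slow but should be feasible because the acceptor is a strongly polarised aryl enone and because 18, 19, 20, 21 and 22 interconvert under LiOt-Bu/t-BuOH with the β-alkoxy ketone 22 as the thermodynamic sink. The one new stereocentre, C3, is α to the ketone and is set under equilibrium control trans to the bulky C4 substituent (cis ketone 21 epimerises through enolate 20), while C4 and the silyloxy carbinol centre are not touched. The step needs 1,2- over 1,4-addition and a single addition, secured by −78 °C, exactly one equivalent of 17 and a lactolate that stays closed in the cold. It also needs attack by the primary oxygen only, secured by the TIPS group on the benzylic oxygen, which should not migrate under lithium alkoxide conditions.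

Step 10
Reactants: 22 trans ketone
Product: 23 (S)-Ar{(3R,4R)-4-[(R)-Ar(triisopropylsilyloxy)methyl]oxolan-3-yl}methanol
Conditions: L-Selectride, THF, −78 °C; AcOH
Reagents that add atoms: none
Why: Felkin–Anh-controlled reduction with a bulky trialkylborohydride: ring carbon C4 with its branched substituent is the large group, hydride comes anti to it past C3–H, and the lithium β-chelate model (C=O and O1) predicts the same face, so the (S)-carbinol should dominate.

Step 11
Reactants: 23 tris-TIPS ether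
Product: 24 (S)-[(3R,4R)-4-[(R)-hydroxy(4-hydroxy-3-methoxyphenyl)methyl]oxolan-3-yl](4-hydroxy-3-methoxyphenyl)methanol
Conditions: TBAF, AcOH (1:1), THF, 0 °C → rt
Reagents that add atoms: none
Why: Fluoride-mediated cleavage of all three silyl ethers, buffered with acetic acid so that no free phenoxide expels a benzylic oxygen through a p-quinone methide; no stereocentre is touched.

**Compound list**
1 | vanillin | COc1cc(C=O)ccc1O | starting material
2 | 3-methoxy-4-(triisopropylsilyloxy)benzaldehyde | COc1cc(C=O)ccc1O[Si](C(C)C)(C(C)C)C(C)C | intermediate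
3 | 4-bromo-2-methoxyphenol | COc1cc(Br)ccc1O | starting material
4 | (4-bromo-2-methoxyphenoxy)triisopropylsilane | COc1cc(Br)ccc1O[Si](C(C)C)(C(C)C)C(C)C | intermediate
5 | (R)-4-benzyl-1,3-oxazolidin-2-one | O=C1N[C@H](Cc2ccccc2)CO1 | starting material
6 | 4-tert-butoxy-4-oxobutanoic acid | CC(C)(C)OC(=O)CCC(=O)O | starting material
7 | 4-tert-butoxy-4-oxobutanoic pivalic anhydride | CC(C)(C)OC(=O)CCC(=O)OC(=O)C(C)(C)C | intermediate
8 | tert-butyl 4-[(4R)-4-benzyl-2-oxo-1,3-oxazolidin-3-yl]-4-oxobutanoate | CC(C)(C)OC(=O)CCC(=O)N1[C@H](Cc2ccccc2)COC1=O | intermediate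
9 | 4-O-trimethylsilyl ether of 10 | O=C([C@@H](CC(=O)OC(C)(C)C)[C@@H](O[Si](C)(C)C)c1ccc(O[Si](C(C)C)(C(C)C)C(C)C)c(OC)c1)N1[C@H](Cc2ccccc2)COC1=O | intermediate
10 | tert-butyl (3S,4R)-3-{[(4R)-4-benzyl-2-oxo-1,3-oxazolidin-3-yl]carbonyl}-4-hydroxy-4-Ar-butanoate | O=C([C@@H](CC(=O)OC(C)(C)C)[C@@H](O)c1ccc(O[Si](C(C)C)(C(C)C)C(C)C)c(OC)c1)N1[C@H](Cc2ccccc2)COC1=O | intermediate
11 | 4-O-TIPS ether of 10 | O=C([C@@H](CC(=O)OC(C)(C)C)[C@@H](O[Si](C(C)C)(C(C)C)C(C)C)c1ccc(O[Si](C(C)C)(C(C)C)C(C)C)c(OC)c1)N1[C@H](Cc2ccccc2)COC1=O | intermediate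
12 | tert-butyl (3R,4R)-3-(hydroxymethyl)-4-Ar-4-(triisopropylsilyloxy)butanoate | OC[C@@H](CC(=O)OC(C)(C)C)[C@@H](O[Si](C(C)C)(C(C)C)C(C)C)c1ccc(O[Si](C(C)C)(C(C)C)C(C)C)c(OC)c1 | intermediate
13 | (4R)-4-[(R)-Ar(triisopropylsilyloxy)methyl]oxolan-2-one | O=C1C[C@@H]([C@@H](O[Si](C(C)C)(C(C)C)C(C)C)c2ccc(O[Si](C(C)C)(C(C)C)C(C)C)c(OC)c2)CO1 | intermediate
14 | 3-[(dimethylamino)methyl] derivative of 13 (C3 mainly trans, not defined) | CN(C)CC1C(=O)OC[C@@H]1[C@@H](O[Si](C(C)C)(C(C)C)C(C)C)c1ccc(O[Si](C(C)C)(C(C)C)C(C)C)c(OC)c1 | intermediate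
15 | trimethylammonium iodide derived from 14 | C[N+](C)(C)CC1C(=O)OC[C@@H]1[C@@H](O[Si](C(C)C)(C(C)C)C(C)C)c1ccc(O[Si](C(C)C)(C(C)C)C(C)C)c(OC)c1.[I-] | intermediate
16 | (4R)-3-methylidene-4-[(R)-Ar(triisopropylsilyloxy)methyl]oxolan-2-one | C=C1C(=O)OC[C@@H]1[C@@H](O[Si](C(C)C)(C(C)C)C(C)C)c1ccc(O[Si](C(C)C)(C(C)C)C(C)C)c(OC)c1 | intermediate
17 | [3-methoxy-4-(triisopropylsilyloxy)phenyl]lithium | [Li]c1ccc(O[Si](C(C)C)(C(C)C)C(C)C)c(OC)c1 | intermediate
18 | lithium (4R)-2-Ar-3-methylidene-4-[(R)-Ar(triisopropylsilyloxy)methyl]oxolan-2-olate (C2 epimers) | C=C1C([O-])(c2ccc(O[Si](C(C)C)(C(C)C)C(C)C)c(OC)c2)OC[C@@H]1[C@@H](O[Si](C(C)C)(C(C)C)C(C)C)c1ccc(O[Si](C(C)C)(C(C)C)C(C)C)c(OC)c1.[Li+] | intermediate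
19 | lithium (2R)-2-[(R)-Ar(triisopropylsilyloxy)methyl]-3-(Ar-carbonyl)but-3-en-1-olate | [Li+].[O-]C[C@@H](C(=C)C(=O)c1ccc(O[Si](C(C)C)(C(C)C)C(C)C)c(OC)c1)[C@@H](O[Si](C(C)C)(C(C)C)C(C)C)c1ccc(O[Si](C(C)C)(C(C)C)C(C)C)c(OC)c1 | intermediate
20 | lithium Ar{(4R)-4-[(R)-Ar(triisopropylsilyloxy)methyl]oxolan-3-ylidene}methanolate | [Li+].[O-]C(c1ccc(O[Si](C(C)C)(C(C)C)C(C)C)c(OC)c1)=C1COC[C@@H]1[C@@H](O[Si](C(C)C)(C(C)C)C(C)C)c1ccc(O[Si](C(C)C)(C(C)C)C(C)C)c(OC)c1 | intermediate
21 | (3S,4R) cis epimer of 22 | COc1cc(C(=O)[C@@H]2COC[C@@H]2[C@@H](O[Si](C(C)C)(C(C)C)C(C)C)c2ccc(O[Si](C(C)C)(C(C)C)C(C)C)c(OC)c2)ccc1O[Si](C(C)C)(C(C)C)C(C)C | intermediate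
22 | [(3R,4R)-4-{(R)-Ar(triisopropylsilyloxy)methyl}oxolan-3-yl](Ar)methanone | COc1cc(C(=O)[C@H]2COC[C@@H]2[C@@H](O[Si](C(C)C)(C(C)C)C(C)C)c2ccc(O[Si](C(C)C)(C(C)C)C(C)C)c(OC)c2)ccc1O[Si](C(C)C)(C(C)C)C(C)C | intermediate
23 | (S)-Ar{(3R,4R)-4-[(R)-Ar(triisopropylsilyloxy)methyl]oxolan-3-yl}methanol | COc1cc([C@@H](O)[C@H]2COC[C@@H]2[C@@H](O[Si](C(C)C)(C(C)C)C(C)C)c2ccc(O[Si](C(C)C)(C(C)C)C(C)C)c(OC)c2)ccc1O[Si](C(C)C)(C(C)C)C(C)C | intermediate
24 | (S)-[(3R,4R)-4-[(R)-hydroxy(4-hydroxy-3-methoxyphenyl)methyl]oxolan-3-yl](4-hydroxy-3-methoxyphenyl)methanol | COc1cc([C@@H](O)[C@H]2COC[C@@H]2[C@@H](O)c2ccc(O)c(OC)c2)ccc1O | target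

**Step count**
Total step count: 11. Longest linear sequence: 9 steps (1 → 2 → 10 → 11 → 12 → 13 → 16 → 22 → 23 → 24).

**Steps most likely to fail**

Step 9 (Proposed new method).
- What may go wrong: conjugate addition of the aryl anion to the exocyclic methylene, chain growth by the enolate so formed, a second aryl addition after premature lactol opening, or a 5-endo closure too slow to compete with these.
- Fallback (known chemistry only): it sets out from 13 together with 2 and comes back at 24. The oxolane is closed by a classical 5-exo-tet cyclodehydration of a 1,4-diol, and the carbonyl carbon of 13 now ends as a ring CH2.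
- The LiHMDS enolate of 13 (THF, −78 °C) is added to aldehyde 2 anti to the C4 substituent to give the trans aldol adduct F1 as carbinol epimers. Dess–Martin oxidation gives the β-keto lactone F2.
- Chelation-controlled reduction with Zn(BH4)2 (hydride anti to C4 on the zinc chelate) should give the syn (S)-carbinol lactone F3. TIPSOTf/2,6-lutidine then gives the silyl ether F4, and LiBH4/MeOH reduces the lactone to the 1,4-diol F5.
- Mitsunobu cyclodehydration (PPh3, DIAD, THF) closes the tetrasilylated oxolane F6, and TBAF/AcOH gives 24.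

Step 4.
- What may go wrong: slow turnover or eroded anti and facial selectivity because the extra ester carbonyl competes for magnesium, and ionisation of the electron-rich carbinol during TMS removal.
- Fallback: it sets out from 2 and comes back at 12. The two centres are set one after the other without an auxiliary.
- Roskamp homologation of 2 (ethyl diazoacetate, SnCl2 cat., CH2Cl2) gives the β-keto ester F7. Noyori hydrogenation with Ru–(S)-BINAP should give the (R)-β-hydroxy ester F8.
- Fráter–Seebach alkylation of its dianion (LDA, 2.2 equiv, then tert-butyl bromoacetate, kept cold) should give the anti succinate F9. TIPSOTf/2,6-lutidine gives the silyl ether F10, and LiBH4 reduces the ethyl ester in preference to the tert-butyl ester to give 12.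

Step 10.
- What may go wrong: poor facial selectivity of hydride delivery if the ring carbons C2 and C4 are not differentiated well enough.
- Fallback: it sets out from 22 and comes back at 23. Stereocontrol is moved from the substrate to a chiral catalyst.
- Corey–Bakshi–Shibata reduction with the (R)-methyl oxazaborolidine and BH3·SMe2 (THF, −20 °C) delivers the (S)-aryl carbinol by differentiating aryl from alkyl. It should be matched with the substrate bias, and no new compound is made.

**Further compounds**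
F1 | step 9 | (3S,4R)-3-[hydroxy(Ar)methyl]-4-[(R)-Ar(triisopropylsilyloxy)methyl]oxolan-2-one (carbinol epimers) | COc1cc(C(O)[C@H]2C(=O)OC[C@@H]2[C@@H](O[Si](C(C)C)(C(C)C)C(C)C)c2ccc(O[Si](C(C)C)(C(C)C)C(C)C)c(OC)c2)ccc1O[Si](C(C)C)(C(C)C)C(C)C
F2 | step 9 | (3S,4R)-3-(Ar-carbonyl)-4-[(R)-Ar(triisopropylsilyloxy)methyl]oxolan-2-one | COc1cc(C(=O)[C@H]2C(=O)OC[C@@H]2[C@@H](O[Si](C(C)C)(C(C)C)C(C)C)c2ccc(O[Si](C(C)C)(C(C)C)C(C)C)c(OC)c2)ccc1O[Si](C(C)C)(C(C)C)C(C)C
F3 | step 9 | (3S,4R)-3-[(S)-hydroxy(Ar)methyl]-4-[(R)-Ar(triisopropylsilyloxy)methyl]oxolan-2-one | COc1cc([C@@H](O)[C@H]2C(=O)OC[C@@H]2[C@@H](O[Si](C(C)C)(C(C)C)C(C)C)c2ccc(O[Si](C(C)C)(C(C)C)C(C)C)c(OC)c2)ccc1O[Si](C(C)C)(C(C)C)C(C)C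
F4 | step 9 | O-TIPS ether of F3 | COc1cc([C@@H](O[Si](C(C)C)(C(C)C)C(C)C)[C@H]2C(=O)OC[C@@H]2[C@@H](O[Si](C(C)C)(C(C)C)C(C)C)c2ccc(O[Si](C(C)C)(C(C)C)C(C)C)c(OC)c2)ccc1O[Si](C(C)C)(C(C)C)C(C)C
F5 | step 9 | (2R,3R)-2-[(S)-Ar(triisopropylsilyloxy)methyl]-3-[(R)-Ar(triisopropylsilyloxy)methyl]butane-1,4-diol | COc1cc([C@@H](O[Si](C(C)C)(C(C)C)C(C)C)[C@@H](CO)[C@H](CO)[C@@H](O[Si](C(C)C)(C(C)C)C(C)C)c2ccc(O[Si](C(C)C)(C(C)C)C(C)C)c(OC)c2)ccc1O[Si](C(C)C)(C(C)C)C(C)C
F6 | step 9 | (3R,4R)-3-[(S)-Ar(triisopropylsilyloxy)methyl]-4-[(R)-Ar(triisopropylsilyloxy)methyl]oxolane | COc1cc([C@@H](O[Si](C(C)C)(C(C)C)C(C)C)[C@H]2COC[C@@H]2[C@@H](O[Si](C(C)C)(C(C)C)C(C)C)c2ccc(O[Si](C(C)C)(C(C)C)C(C)C)c(OC)c2)ccc1O[Si](C(C)C)(C(C)C)C(C)C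
F7 | step 4 | ethyl 3-Ar-3-oxopropanoate | CCOC(=O)CC(=O)c1ccc(O[Si](C(C)C)(C(C)C)C(C)C)c(OC)c1
F8 | step 4 | ethyl (R)-3-Ar-3-hydroxypropanoate | CCOC(=O)C[C@@H](O)c1ccc(O[Si](C(C)C)(C(C)C)C(C)C)c(OC)c1
F9 | step 4 | 4-tert-butyl 1-ethyl (2S)-2-[(R)-Ar(hydroxy)methyl]butanedioate | CCOC(=O)[C@@H](CC(=O)OC(C)(C)C)[C@@H](O)c1ccc(O[Si](C(C)C)(C(C)C)C(C)C)c(OC)c1
F10 | step 4 | O-TIPS ether of F9 | CCOC(=O)[C@@H](CC(=O)OC(C)(C)C)[C@@H](O[Si](C(C)C)(C(C)C)C(C)C)c1ccc(O[Si](C(C)C)(C(C)C)C(C)C)c(OC)c1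
F0 | step 10 | none | none
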